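**Retrosynthetic overview**

1. The C6=C7 double bond of the cyclohexene ring (C3a–C4–C5–C6=C7–C7a, indene numbering) marks that ring as a Diels–Alder adduct: cleaving C4–C5 and C3a–C7a opens both rings to one acyclic (2E,4Z,7E,9E,11E)-pentaenoate (dienophile C2=C3, diene C7=C8–C9=C10, chain numbering), the polyene of the presumed biosynthesis.
2. The styryl-bearing quaternary carbon C5 is thereby an sp2 diene terminus (chain C10), so its bond to the styryl CH is an sp2–sp2 bond and is cut to a (9E)-dienyl iodide and an (E)-styrylstannane; the Stille coupling that makes it completes the triene and sets off the cycloaddition in the same flask.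
3. Ring order: no ring before the key step; the cyclohexene ring and, through the C3a–C7a bond and the three-atom tether C1–C2=C3, the cyclopentene ring close together, with four stereocenters (two adjacent quaternary) relayed from the one bought stereocenter C1 (chain C6).
4. The iodotetraenoate comes linearly from methyl (S)-3-hydroxy-2-methylpropanoate: Wittig (7E), Corey–Fuchs/ethylation and hydrozirconation–iodination (9E iodide) on one arm, then Still–Gennari (4Z) and Wittig (2E) olefinations on the other.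
5. The methyl ester activates the dienophile through the cascade and is removed last by SN2 demethylation.

Key step: step 13

Remark: acyclic compounds are numbered along the C1–C12 chain of the pentaenoate; chain C6, C2, C3, C7 and C10 become C1, C4, C3a, C7a and C5 of the indene. Compounds 1, 4, 13, 17 and 20 are taken as catalogue compounds.

**Route**

Step 1
Reactants: 1 methyl (2S)-3-hydroxy-2-methylpropanoate
Product: 2 methyl (2S)-3-[(tert-butyldimethylsilyl)oxy]-2-methylpropanoate
Conditions: TBSCl, imidazole, DMF, 0 °C→rt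
Reagents that add atoms: tert-butyldimethylsilyl chloride, CC(C)(C)[Si](C)(C)Cl
Why: Imidazole-promoted silylation of a primary alcohol, which leaves the stereocenter untouched.

Step 2
Reactants: 2 methyl (2S)-3-[(tert-butyldimethylsilyl)oxy]-2-methylpropanoate
Product: 3 (2S)-3-[(tert-butyldimethylsilyl)oxy]-2-methylpropanal
Conditions: i-Bu2AlH, CH2Cl2, −78 °C; aq. KNaC4H4O6
Reagents that add atoms: none
Why: Partial reduction of the ester stops at the aluminium hemiacetal at −78 °C and should release the aldehyde on work-up, the α-stereocenter being kept if the aldehyde is used cold and at once.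

Step 3
Reactants: 3 (2S)-3-[(tert-butyldimethylsilyl)oxy]-2-methylpropanal, 4 2-(triphenylphosphoranylidene)butanal
Product: 5 (2E,4R)-5-[(tert-butyldimethylsilyl)oxy]-2-ethyl-4-methylpent-2-enal
Conditions: PhMe, 90 °C
Reagents that add atoms: none
Why: Wittig olefination with a formyl-stabilised ylide runs without base and should give the (E)-trisubstituted enal (chain C7=C8), the usual outcome for stabilised ylides, while the hindered product enal does not react a second time.

Step 4
Reactants: 5 (2E,4R)-5-[(tert-butyldimethylsilyl)oxy]-2-ethyl-4-methylpent-2-enal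
Product: 6 tert-butyl{[(2R,3E)-6,6-dibromo-4-ethyl-2-methylhexa-3,5-dien-1-yl]oxy}dimethylsilane
Conditions: CBr4, PPh3, Zn, CH2Cl2, 0 °C→rt
Reagents that add atoms: carbon tetrabromide, BrC(Br)(Br)Br
Why: First stage of the Corey–Fuchs reaction, a Wittig-type dibromo-olefination by Ph3P=CBr2 formed in the flask under neutral conditions that spare the silyl ether and the E olefin.

Step 5
Reactants: 6 tert-butyl{[(2R,3E)-6,6-dibromo-4-ethyl-2-methylhexa-3,5-dien-1-yl]oxy}dimethylsilane
Product: 8 tert-butyl{[(2R,3E)-4-ethyl-2-methyloct-3-en-5-yn-1-yl]oxy}dimethylsilane, via lithium acetylide 7 (not isolated)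
Conditions: n-BuLi (2.2 equiv), THF, −78→0 °C; then EtI, DMPU, −78 °C→rt
Reagents that add atoms: iodoethane, CCI
Why: Second stage of the Corey–Fuchs reaction, in which Br/Li exchange, α-elimination with 1,2-shift and deprotonation give the lithium acetylide, and SN2 alkylation with EtI in the presence of DMPU gives the internal alkyne.

Step 6
Reactants: 8 tert-butyl{[(2R,3E)-4-ethyl-2-methyloct-3-en-5-yn-1-yl]oxy}dimethylsilane
Product: 10 tert-butyl{[(2R,3E,5E)-4-ethyl-6-iodo-2-methylocta-3,5-dien-1-yl]oxy}dimethylsilane, via alkenylzirconocene chloride 9 (not isolated)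
Conditions: Cp2Zr(H)Cl, THF, 25→45 °C; then I2, THF, −30 °C, dark
Reagents that add atoms: iodine, II
Why: syn-Hydrozirconation of the internal alkyne should place zirconium on chain C10, the alkyne carbon flanked by the unbranched ethyl group and not by the α-branched alkenyl group (equilibration with excess Cp2Zr(H)Cl), and iodinolysis of the C–Zr bond with retention gives the (E)-iodide with iodine trans to the diene chain.

Step 7
Reactants: 10 tert-butyl{[(2R,3E,5E)-4-ethyl-6-iodo-2-methylocta-3,5-dien-1-yl]oxy}dimethylsilane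
Product: 11 (2R,3E,5E)-4-ethyl-6-iodo-2-methylocta-3,5-dien-1-ol
Conditions: HF·pyridine, pyridine, THF, 0 °C→rt
Reagents that add atoms: none
Why: Fluoride cleavage of the primary silyl ether under buffered, non-basic conditions that do not touch the iododiene.

Step 8
Reactants: 11 (2R,3E,5E)-4-ethyl-6-iodo-2-methylocta-3,5-dien-1-ol
Product: 12 (2R,3E,5E)-4-ethyl-6-iodo-2-methylocta-3,5-dienal
Conditions: Dess–Martin periodinane, pyridine, CH2Cl2, 0 °C; used crude at once
Reagents that add atoms: none
Why: Dess–Martin oxidation in buffered CH2Cl2 should give the α-chiral β,γ-unsaturated aldehyde without a base able to enolise it, and A(1,3) strain with the C8 ethyl group keeps the C6–H bond in the diene plane and so slows epimerisation or conjugation.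

Step 9
Reactants: 13 methyl 2-[bis(2,2,2-trifluoroethoxy)phosphoryl]acetate
Product: 14 methyl 2-[bis(2,2,2-trifluoroethoxy)phosphoryl]butanoate (racemic)
Conditions: NaH, THF, 0 °C; then EtI, rt
Reagents that add atoms: iodoethane, CCI
Why: C-Alkylation of the sodium salt of the phosphonoacetate with a primary iodide (phosphonate alkylation).

Step 10
Reactants: 12 (2R,3E,5E)-4-ethyl-6-iodo-2-methylocta-3,5-dienal, 14 methyl 2-[bis(2,2,2-trifluoroethoxy)phosphoryl]butanoate
Product: 15 methyl (2Z,4R,5E,7E)-2,6-diethyl-8-iodo-4-methyldeca-2,5,7-trienoate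
Conditions: 14, KN(SiMe3)2, 18-crown-6, THF, −78 °C; then 12, −78 °C
Reagents that add atoms: none
Why: Still–Gennari olefination, in which the electron-poor bis(trifluoroethyl) phosphonate under dissociating conditions eliminates fast from the kinetic adduct and should give the (Z)-trisubstituted enoate (chain C4=C5), the weakly basic phosphonate anion and the low temperature preserving C6.

Step 11
Reactants: 15 methyl (2Z,4R,5E,7E)-2,6-diethyl-8-iodo-4-methyldeca-2,5,7-trienoate
Product: 16 (2Z,4R,5E,7E)-2,6-diethyl-8-iodo-4-methyldeca-2,5,7-trien-1-ol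
Conditions: i-Bu2AlH, CH2Cl2, −78 °C; aq. KNaC4H4O6
Reagents that add atoms: none
Why: 1,2-Reduction of the enoate to the allylic alcohol at low temperature, to which the vinyl iodide and the olefin geometries are inert.

Step 12
Reactants: 16 (2Z,4R,5E,7E)-2,6-diethyl-8-iodo-4-methyldeca-2,5,7-trien-1-ol, 17 methyl 2-(triphenylphosphoranylidene)propanoate
Product: 19 methyl (2E,4Z,6S,7E,9E)-4,8-diethyl-10-iodo-2,6-dimethyldodeca-2,4,7,9-tetraenoate, via trienal 18 (not isolated)
Conditions: MnO2, CH2Cl2, rt; then 17, 25–40 °C, dark; product stored cold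
Reagents that add atoms: none
Why: Tandem allylic oxidation–Wittig reaction, in which MnO2 oxidises only the allylic alcohol and the stabilised ylide traps the (Z)-enal as it forms to give the new (2E)-olefin, so the sensitive aldehyde is never isolated and the mixture stays below the temperature of cycloaddition.

Step 13
Reactants: 19 methyl (2E,4Z,6S,7E,9E)-4,8-diethyl-10-iodo-2,6-dimethyldodeca-2,4,7,9-tetraenoate, 20 (E)-tributyl(2-phenylethenyl)stannane
Product: 22 methyl (1S,3aS,4S,5R,7aR)-3,5,7-triethyl-1,4-dimethyl-5-[(E)-2-phenylethenyl]-3a,4,5,7a-tetrahydro-1H-indene-4-carboxylate, via pentaenoate 21 (not isolated)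
Conditions: Pd2(dba)3 (5 mol%), AsPh3 (20 mol%), CuI (10 mol%), DMF, 25 °C, dark; then PhMe, BHT, 60 °C
Reagents that add atoms: none
Why: Oxidative addition of the C10–I bond of 19 to zerovalent palladium, Cu-assisted Sn-to-Pd transfer of the styryl group of 20 and reductive elimination form the C10–C11 bond with retention of both olefin geometries under neutral conditions that leave the acidic bis-allylic C6–H alone, and the triene thus completed makes C7=C8–C9=C10 a diene that adds to the C2=C3 enoate on warming. The closest known reaction type is the Stille coupling/intramolecular Diels–Alder cascade of trienoates, here in the fused (type 1) mode that copies the presumed biosynthesis. The cyclohexene ring closes by the suprafacial [4+2] cycloaddition (bonds C2–C10 and C3–C7), and the cyclopentene ring closes through the same C3–C7 bond as the annulation of the three-atom tether C4=C5–C6, which the 4Z geometry holds within reach. Indene C5 takes its configuration from the 9E geometry (styryl outside, ethyl inside), C4 from the 2E geometry with the ester endo, the trans fusion C3a/C7a from the same endo, tether-anti transition state, and the absolute sense of all four from C6, whose hydrogen eclipses the C7=C8 bond to avoid A(1,3) strain with the C8 ethyl group so that the dienophile adds to the diene face opposite the C6 methyl group. The step needs endo over exo selectivity and one diene face; the first should be secured by the E ester together with the clash between the C4 and C8 ethyl groups in the cis-fused transition state, the second by the A(1,3) strain.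

Step 14
Reactants: 22 methyl (1S,3aS,4S,5R,7aR)-3,5,7-triethyl-1,4-dimethyl-5-[(E)-2-phenylethenyl]-3a,4,5,7a-tetrahydro-1H-indene-4-carboxylate
Product: 23 (1S,3aS,4S,5R,7aR)-3,5,7-triethyl-1,4-dimethyl-5-[(E)-2-phenylethenyl]-3a,4,5,7a-tetrahydro-1H-indene-4-carboxylic acid
Conditions: NaSEt, DMF, 90 °C, degassed; then 1 M HCl
Reagents that add atoms: none
Why: SN2 demethylation by thiolate at the O-methyl carbon is insensitive to the hindrance at the acyl carbon, which sits between two quaternary centers, and cannot epimerise any stereocenter.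

**Compound list**

1 | methyl (2S)-3-hydroxy-2-methylpropanoate | OC[C@H](C)C(=O)OC | starting material
2 | methyl (2S)-3-[(tert-butyldimethylsilyl)oxy]-2-methylpropanoate | CC(C)(C)[Si](C)(C)OC[C@H](C)C(=O)OC | intermediate
3 | (2S)-3-[(tert-butyldimethylsilyl)oxy]-2-methylpropanal | CC(C)(C)[Si](C)(C)OC[C@H](C)C=O | intermediate
4 | 2-(triphenylphosphoranylidene)butanal | CCC(C=O)=P(c1ccccc1)(c1ccccc1)c1ccccc1 | starting material
5 | (2E,4R)-5-[(tert-butyldimethylsilyl)oxy]-2-ethyl-4-methylpent-2-enal | CC(C)(C)[Si](C)(C)OC[C@H](C)/C=C(CC)/C=O | intermediate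
6 | tert-butyl{[(2R,3E)-6,6-dibromo-4-ethyl-2-methylhexa-3,5-dien-1-yl]oxy}dimethylsilane | CC(C)(C)[Si](C)(C)OC[C@H](C)/C=C(CC)/C=C(Br)Br | intermediate
7 | {(3E,5R)-6-[(tert-butyldimethylsilyl)oxy]-3-ethyl-5-methylhex-3-en-1-yn-1-yl}lithium | CC(C)(C)[Si](C)(C)OC[C@H](C)/C=C(CC)/C#C[Li] | intermediate
8 | tert-butyl{[(2R,3E)-4-ethyl-2-methyloct-3-en-5-yn-1-yl]oxy}dimethylsilane | CC(C)(C)[Si](C)(C)OC[C@H](C)/C=C(CC)/C#CCC | intermediate
9 | chlorobis(cyclopentadienyl){(3E,5E,7R)-8-[(tert-butyldimethylsilyl)oxy]-5-ethyl-7-methylocta-3,5-dien-3-yl}zirconium (cyclopentadienyl rings drawn σ-bonded) | CC(C)(C)[Si](C)(C)OC[C@H](C)/C=C(CC)/C=C(/[Zr](Cl)(C1C=CC=C1)C1C=CC=C1)CC | intermediate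
10 | tert-butyl{[(2R,3E,5E)-4-ethyl-6-iodo-2-methylocta-3,5-dien-1-yl]oxy}dimethylsilane | CC(C)(C)[Si](C)(C)OC[C@H](C)/C=C(CC)/C=C(/I)CC | intermediate
11 | (2R,3E,5E)-4-ethyl-6-iodo-2-methylocta-3,5-dien-1-ol | OC[C@H](C)/C=C(CC)/C=C(/I)CC | intermediate
12 | (2R,3E,5E)-4-ethyl-6-iodo-2-methylocta-3,5-dienal | O=C[C@H](C)/C=C(CC)/C=C(/I)CC | intermediate
13 | methyl 2-[bis(2,2,2-trifluoroethoxy)phosphoryl]acetate | COC(=O)CP(=O)(OCC(F)(F)F)OCC(F)(F)F | starting material
14 | methyl 2-[bis(2,2,2-trifluoroethoxy)phosphoryl]butanoate (racemic) | CCC(C(=O)OC)P(=O)(OCC(F)(F)F)OCC(F)(F)F | intermediate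
15 | methyl (2Z,4R,5E,7E)-2,6-diethyl-8-iodo-4-methyldeca-2,5,7-trienoate | COC(=O)/C(CC)=C\[C@H](C)/C=C(CC)/C=C(/I)CC | intermediate
16 | (2Z,4R,5E,7E)-2,6-diethyl-8-iodo-4-methyldeca-2,5,7-trien-1-ol | OC/C(CC)=C\[C@H](C)/C=C(CC)/C=C(/I)CC | intermediate
17 | methyl 2-(triphenylphosphoranylidene)propanoate | COC(=O)C(C)=P(c1ccccc1)(c1ccccc1)c1ccccc1 | starting material
18 | (2Z,4R,5E,7E)-2,6-diethyl-8-iodo-4-methyldeca-2,5,7-trienal | O=C/C(CC)=C\[C@H](C)/C=C(CC)/C=C(/I)CC | intermediate
19 | methyl (2E,4Z,6S,7E,9E)-4,8-diethyl-10-iodo-2,6-dimethyldodeca-2,4,7,9-tetraenoate | COC(=O)/C(C)=C/C(CC)=C\[C@H](C)/C=C(CC)/C=C(/I)CC | intermediate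
20 | (E)-tributyl(2-phenylethenyl)stannane | CCCC[Sn](CCCC)(CCCC)/C=C/c1ccccc1 | starting material
21 | methyl (2E,4Z,6R,7E,9E,11E)-4,8,10-triethyl-2,6-dimethyl-12-phenyldodeca-2,4,7,9,11-pentaenoate | COC(=O)/C(C)=C/C(CC)=C\[C@H](C)/C=C(CC)/C=C(CC)/C=C/c1ccccc1 | intermediate
22 | methyl (1S,3aS,4S,5R,7aR)-3,5,7-triethyl-1,4-dimethyl-5-[(E)-2-phenylethenyl]-3a,4,5,7a-tetrahydro-1H-indene-4-carboxylate | CCC1=C[C@](/C=C/c2ccccc2)(CC)[C@@](C)(C(=O)OC)[C@@H]2C(CC)=C[C@H](C)[C@@H]12 | intermediate
23 | (1S,3aS,4S,5R,7aR)-3,5,7-triethyl-1,4-dimethyl-5-[(E)-2-phenylethenyl]-3a,4,5,7a-tetrahydro-1H-indene-4-carboxylic acid | CCC1=C[C@](/C=C/c2ccccc2)(CC)[C@@](C)(C(=O)O)[C@@H]2C(CC)=C[C@H](C)[C@@H]12 | target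

**Step count and risks**

Total step count: 14. Longest linear sequence: 13 steps (steps 1–8 and 10–14; step 9 is a one-step side branch).

Steps most likely to fail:

Step 13 (key cascade). The pentaenoate may need more heat for the cycloaddition than the (4Z)-dienoate tolerates, so that a [1,5]-hydrogen shift from C6 toward C2 erodes the stereocenter. The exo (cis-fused) mode may also compete, and the iododiene of 19 may cyclise before it is coupled. The fallback sets out from 19 and returns at 23; it raises the dienophile to the aldehyde level so that the cycloaddition can be run cold under Lewis acid catalysis. Reduction of 19 with i-Bu2AlH (CH2Cl2, −78 °C) should give (2E,4Z,6S,7E,9E)-4,8-diethyl-10-iodo-2,6-dimethyldodeca-2,4,7,9-tetraen-1-ol F1, and MnO2 oxidation (2E,4Z,6S,7E,9E)-4,8-diethyl-10-iodo-2,6-dimethyldodeca-2,4,7,9-tetraenal F2. Stille coupling with 20 at 25 °C (Pd2(dba)3, AsPh3, CuI, DMF) should give (2E,4Z,6R,7E,9E,11E)-4,8,10-triethyl-2,6-dimethyl-12-phenyldodeca-2,4,7,9,11-pentaenal F3. This is not warmed but treated with Me2AlCl in CH2Cl2 at −78 °C, where the coordinated enal should cyclise through the same endo transition state to (1S,3aS,4S,5R,7aR)-3,5,7-triethyl-1,4-dimethyl-5-[(E)-2-phenylethenyl]-3a,4,5,7a-tetrahydro-1H-indene-4-carbaldehyde F4. Pinnick oxidation (NaClO2, NaH2PO4, 2-methylbut-2-ene, t-BuOH/H2O) of this hindered aldehyde gives 23.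

Step 6 (hydrozirconation–iodination). Zirconium may add in part to the alkyne carbon next to the alkenyl group, or the diene may be reduced further, so that regioisomeric iodides form that are hard to separate. The fallback sets out from 8 and returns at 10. Cu-catalysed syn-borylcupration/protonation (CuCl, NaOt-Bu, P(p-tolyl)3, B2pin2, MeOH, THF, rt), in which copper takes the alkyne carbon next to the alkenyl group and boron the ethyl-bearing carbon, should give tert-butyl{[(2R,3E,5Z)-4-ethyl-2-methyl-6-(4,4,5,5-tetramethyl-1,3,2-dioxaborolan-2-yl)octa-3,5-dien-1-yl]oxy}dimethylsilane F5. KHF2 (MeOH/H2O) should convert it into potassium {(3Z,5E,7R)-8-[(tert-butyldimethylsilyl)oxy]-5-ethyl-7-methylocta-3,5-dien-3-yl}trifluoroborate F6. Iododeboronation with NaI and TsN(Cl)Na (chloramine-T) in THF/H2O, which goes with retention, gives 10.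

Step 10 (olefination of aldehyde 12). Enolisation of the β,γ-unsaturated aldehyde toward the diene may epimerise C6 or move the double bond into conjugation before or during the olefination, and Z selectivity with the α-ethyl phosphonate may be incomplete. The fallback sets out from 11 and returns at 16; it reverses the polarity of the olefination so that C6 is never α to a carbonyl group. Appel iodination (I2, PPh3, imidazole) should give (2R,3E,5E)-4-ethyl-1,6-diiodo-2-methylocta-3,5-diene F7, and PPh3 in MeCN at 80 °C [(2R,3E,5E)-4-ethyl-6-iodo-2-methylocta-3,5-dien-1-yl]triphenylphosphonium iodide F8. Wittig reaction of its ylide (NaN(SiMe3)2, THF, −78 °C) with 1-[(tert-butyldimethylsilyl)oxy]butan-2-one, a non-stabilised ylide/α-alkoxy ketone combination that is Z-selective for the trisubstituted olefin, should give tert-butyl{[(2Z,4R,5E,7E)-2,6-diethyl-8-iodo-4-methyldeca-2,5,7-trien-1-yl]oxy}dimethylsilane F9. HF·pyridine then gives 16.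

**Further compounds**

F1 | step 13 | (2E,4Z,6S,7E,9E)-4,8-diethyl-10-iodo-2,6-dimethyldodeca-2,4,7,9-tetraen-1-ol | OC/C(C)=C/C(CC)=C\[C@H](C)/C=C(CC)/C=C(/I)CC
F2 | step 13 | (2E,4Z,6S,7E,9E)-4,8-diethyl-10-iodo-2,6-dimethyldodeca-2,4,7,9-tetraenal | O=C/C(C)=C/C(CC)=C\[C@H](C)/C=C(CC)/C=C(/I)CC
F3 | step 13 | (2E,4Z,6R,7E,9E,11E)-4,8,10-triethyl-2,6-dimethyl-12-phenyldodeca-2,4,7,9,11-pentaenal | O=C/C(C)=C/C(CC)=C\[C@H](C)/C=C(CC)/C=C(CC)/C=C/c1ccccc1
F4 | step 13 | (1S,3aS,4S,5R,7aR)-3,5,7-triethyl-1,4-dimethyl-5-[(E)-2-phenylethenyl]-3a,4,5,7a-tetrahydro-1H-indene-4-carbaldehyde | CCC1=C[C@](/C=C/c2ccccc2)(CC)[C@@](C)(C=O)[C@@H]2C(CC)=C[C@H](C)[C@@H]12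
F5 | step 6 | tert-butyl{[(2R,3E,5Z)-4-ethyl-2-methyl-6-(4,4,5,5-tetramethyl-1,3,2-dioxaborolan-2-yl)octa-3,5-dien-1-yl]oxy}dimethylsilane | CC(C)(C)[Si](C)(C)OC[C@H](C)/C=C(CC)/C=C(/B1OC(C)(C)C(C)(C)O1)CC
F6 | step 6 | potassium {(3Z,5E,7R)-8-[(tert-butyldimethylsilyl)oxy]-5-ethyl-7-methylocta-3,5-dien-3-yl}trifluoroborate | CC(C)(C)[Si](C)(C)OC[C@H](C)/C=C(CC)/C=C(/[B-](F)(F)F)CC.[K+]
F7 | step 10 | (2R,3E,5E)-4-ethyl-1,6-diiodo-2-methylocta-3,5-diene | IC[C@H](C)/C=C(CC)/C=C(/I)CC
F8 | step 10 | [(2R,3E,5E)-4-ethyl-6-iodo-2-methylocta-3,5-dien-1-yl]triphenylphosphonium iodide | [I-].c1ccccc1[P+](c1ccccc1)(c1ccccc1)C[C@H](C)/C=C(CC)/C=C(/I)CC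
F9 | step 10 | tert-butyl{[(2Z,4R,5E,7E)-2,6-diethyl-8-iodo-4-methyldeca-2,5,7-trien-1-yl]oxy}dimethylsilane | CC(C)(C)[Si](C)(C)OC/C(CC)=C\[C@H](C)/C=C(CC)/C=C(/I)CC
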